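## Retrosynthetic overview

1. The target is (13S,14R)-labd-8(17)-ene-13,14,15-triol 14-propionate 15-acetate. The two esters go on last (primary C15, then secondary C14), which leads back to the triol and its 14,15-acetonide.
2. Key disconnection C13–C14: a one-pot lithiation–borylation–oxidation joins fragment 1 (C1–C13 with C16–C20, as a C13 secondary 2,4,6-triisopropylbenzoate) to fragment 2 (C14, C15 and both their oxygens, as an (S)-dioxolan-4-yl boronic ester).
3. Enabling feature: the acyclic vicinal diol C13(OH)–C14(O) in the side chain on C9 of ring B. C13 carries only CH3-16, CH2-12 and oxygen, so its oxygen can serve first as directing and leaving group (hindered benzoate) and then be returned from boron; the only other reactive site, the exocyclic C8=C17 methylene on ring B, should tolerate s-BuLi at −60 °C and basic peroxide.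
4. Fragment 1 comes from (+)-manool by cleavage of its own C13–C14 bond (its 13R centre is the wrong one and is erased), enzymatic reduction and Mitsunobu inversion. Fragment 2 comes from a silyloxyacetaldehyde by enantioselective CuCl-catalysed borylation.
5. Ring order: rings A and B (the trans-decalin) come intact from manool. The only rings formed are temporary, the dioxolane (step 4) and the dioxaborinane (step 5), removed again in steps 7 and 6.

Key step: step 6

Assumption: labdane numbering is used (C8=C17 exocyclic methylene, C13 tertiary carbinol, C14 propionyloxy methine, C15 acetoxymethylene); the target is 5S,9S,10S,13S,14R, and (+)-manool (5S,9S,10S,13R), a commercial natural product, carries the same decalin.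

## Route

Step 1
Reactants: 1 (+)-manool
Product: 2 14,15-dinorlabd-8(17)-en-13-one
Conditions: KMnO4, acetone, 0 °C → rt
Reagents that add atoms: none
Why: Permanganate should dihydroxylate the unhindered monosubstituted C14=C15 vinyl group faster than the hindered exocyclic C8=C17 alkene, and the resulting tertiary α-hydroxy glycol is cleaved at C13–C14 to the methyl ketone (oxidative cleavage of a tertiary vinyl carbinol), with C5, C9 and C10 untouched and no new stereocentre.

Step 2
Reactants: 2 14,15-dinorlabd-8(17)-en-13-one
Product: 3 (13R)-14,15-dinorlabd-8(17)-en-13-ol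
Conditions: (R)-selective alcohol dehydrogenase from Lactobacillus kefir, NADP+ (cat.), i-PrOH (cosolvent and reductant), phosphate buffer pH 7, MgCl2, 30 °C
Reagents that add atoms: none
Why: Biocatalytic asymmetric reduction of a methyl ketone, in which the enzyme pocket places the methyl group in its small site and delivers hydride to the si face, should set C13 as R under catalyst control, independent of the remote decalin.

Step 3
Reactants: 3 (13R)-14,15-dinorlabd-8(17)-en-13-ol
Product: 4 (13S)-14,15-dinorlabd-8(17)-en-13-yl 2,4,6-triisopropylbenzoate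
Conditions: 2,4,6-triisopropylbenzoic acid, PPh3, DIAD, THF, 0 °C → rt
Reagents that add atoms: 2,4,6-triisopropylbenzoic acid, CC(C)c1cc(C(C)C)c(C(=O)O)c(C(C)C)c1
Why: The Mitsunobu reaction displaces the oxyphosphonium by the carboxylate in an SN2 step, so C13 should be inverted cleanly from R to S while the hindered benzoate needed as directing and leaving group for step 6 is installed.

Step 4
Reactants: 5 (tert-butyldimethylsilyloxy)acetaldehyde
Product: 8 (S)-2-(2,2-dimethyl-1,3-dioxolan-4-yl)-4,4,5,5-tetramethyl-1,3,2-dioxaborolane, via hydroxy boronate 6 (not isolated), via boryl diol 7 (not isolated)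
Conditions: CuCl (5 mol %), (R)-DTBM-SEGPHOS (5 mol %), KOt-Bu (10 mol %), B2pin2, MeOH (2 equiv), THF, 30 °C; then CSA, MeOH, rt; then 2,2-dimethoxypropane, acetone, rt
Reagents that add atoms: bis(pinacolato)diboron, CC1(C)OB(OC1(C)C)B2OC(C)(C)C(C)(C)O2; 2,2-dimethoxypropane, COC(C)(C)OC
Why: Enantioselective nucleophilic borylation of an aliphatic aldehyde, in which the copper boryl adds across C=O inside the DTBM-SEGPHOS pocket (ligand antipode chosen to give S at the future C14), is followed by acid methanolysis of the primary silyl ether and acetalisation, which should close the dioxolane without touching the C–B stereocentre.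

Step 5
Reactants: 8 (S)-2-(2,2-dimethyl-1,3-dioxolan-4-yl)-4,4,5,5-tetramethyl-1,3,2-dioxaborolane
Product: 10 (S)-2-(2,2-dimethyl-1,3-dioxolan-4-yl)-5,5-dimethyl-1,3,2-dioxaborinane, via diethanolamine boronate 9 (not isolated)
Conditions: diethanolamine, Et2O, rt; then neopentyl glycol, Et2O/0.1 M aq HCl, rt
Reagents that add atoms: neopentyl glycol, OCC(C)(C)CO
Why: Boronic ester transesterification through the tetracoordinate diethanolamine adduct, which dilute acid releases and neopentyl glycol recaptures, should give the less hindered six-membered boronic ester that step 6 requires, and the C–B stereocentre is not involved.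

Step 6
Reactants: 4 (13S)-14,15-dinorlabd-8(17)-en-13-yl 2,4,6-triisopropylbenzoate; 10 (S)-2-(2,2-dimethyl-1,3-dioxolan-4-yl)-5,5-dimethyl-1,3,2-dioxaborinane
Product: 14 (13S,14R)-14,15-O-isopropylidenelabd-8(17)-ene-13,14,15-triol, via lithiated benzoate 11 (not isolated), via boron ate complex 12 (not isolated), via tertiary boronic ester 13 (not isolated)
Conditions: s-BuLi, TMEDA, CPME, −60 °C; then 10, −60 °C, then 50 °C; then NaOH (2 M aq), H2O2 (30%), THF, 0 °C → rt
Reagents that add atoms: hydrogen peroxide, OO
Why: Proposed new method: the benzoate carbonyl directs s-BuLi/TMEDA to the C13–H bond, the configurationally stable tertiary α-oxy organolithium 11 adds to the boron of 10 to give ate complex 12, C14 then migrates from boron to C13 anti to the departing carboxylate (1,2-metalate rearrangement), and H2O2/NaOH replaces boron by hydroxyl. The closest known reaction type is the lithiation–borylation–oxidation of secondary dialkyl 2,4,6-triisopropylbenzoates (4-arylbutan-2-yl esters, of which 4 is a direct analogue) with neopentyl glycol boronic esters to give tertiary alcohols, together with the 1,2-migration of α-alkoxyalkyl groups known from the Matteson homologation; new here is an α,β-dioxygenated secondary migrating group on a tertiary carbenoid. No ring is closed. C13 is set stereospecifically by substrate control (retention in lithiation and borylation, inversion in the 1,2-shift, retention in the oxidation, so the 13S ester should give the 13S carbinol), and C14 migrates with retention (the S boronate becomes 14R only because C13, once oxidised, outranks C15 in the priority order), so both centres are independent of the remote decalin. The step needs site-selective lithiation (secured by the directing benzoate at −60 °C, where the allylic hydrogens at C7 and C9 next to C8=C17 should not be removed), carbon rather than oxygen migration (favoured by the unhindered neopentyl glycol ester and the good carboxylate leaving group), and no β-elimination of the C15 oxygen (the dioxolane ring keeps the C15–O bond out of anti-periplanar alignment with C14–B and makes it a poor leaving group).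

Step 7
Reactants: 14 (13S,14R)-14,15-O-isopropylidenelabd-8(17)-ene-13,14,15-triol
Product: 15 (13S,14R)-labd-8(17)-ene-13,14,15-triol
Conditions: AcOH/H2O (4:1), 40 °C
Reagents that add atoms: none
Why: Weak-acid hydrolysis of the terminal acetonide should free the 14,15-diol while sparing the acid-sensitive exocyclic C8=C17 alkene and the tertiary C13 carbinol, and no stereocentre is touched.

Step 8
Reactants: 15 (13S,14R)-labd-8(17)-ene-13,14,15-triol
Product: 16 (13S,14R)-13,14-dihydroxylabd-8(17)-en-15-yl acetate
Conditions: AcCl, 2,4,6-collidine, CH2Cl2, −78 °C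
Reagents that add atoms: acetyl chloride, CC(=O)Cl
Why: Sterically controlled acylation with acetyl chloride and a hindered pyridine base at low temperature should esterify only the primary C15 hydroxyl, since the secondary C14 hydroxyl is flanked by the quaternary C13 and the tertiary C13 hydroxyl is inert.

Step 9
Reactants: 16 (13S,14R)-13,14-dihydroxylabd-8(17)-en-15-yl acetate
Product: 17 (13S,14R)-15-acetoxy-13-hydroxylabd-8(17)-en-14-yl propanoate
Conditions: (EtCO)2O, DMAP (cat.), pyridine, 0 °C
Reagents that add atoms: propionic anhydride, CCC(=O)OC(=O)CC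
Why: DMAP-catalysed acylation should esterify the remaining secondary C14 hydroxyl with retention while the tertiary C13 hydroxyl does not react, and the short reaction at 0 °C limits acyl migration between O15 and O14.

## Compound list

1 | (+)-manool, (13R)-labda-8(17),14-dien-13-ol | C=C1CC[C@H]2C(C)(C)CCC[C@]2(C)[C@H]1CC[C@@](C)(O)C=C | starting material
2 | 14,15-dinorlabd-8(17)-en-13-one | C=C1CC[C@H]2C(C)(C)CCC[C@]2(C)[C@H]1CCC(C)=O | intermediate
3 | (13R)-14,15-dinorlabd-8(17)-en-13-ol | C=C1CC[C@H]2C(C)(C)CCC[C@]2(C)[C@H]1CC[C@@H](C)O | intermediate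
4 | (13S)-14,15-dinorlabd-8(17)-en-13-yl 2,4,6-triisopropylbenzoate | C=C1CC[C@H]2C(C)(C)CCC[C@]2(C)[C@H]1CC[C@H](C)OC(=O)c3c(C(C)C)cc(C(C)C)cc3C(C)C | intermediate
5 | (tert-butyldimethylsilyloxy)acetaldehyde | CC(C)(C)[Si](C)(C)OCC=O | starting material
6 | (S)-2-(tert-butyldimethylsilyloxy)-1-(4,4,5,5-tetramethyl-1,3,2-dioxaborolan-2-yl)ethanol (hydroxy boronate) | CC(C)(C)[Si](C)(C)OC[C@@H](O)B1OC(C)(C)C(C)(C)O1 | intermediate
7 | (S)-1-(4,4,5,5-tetramethyl-1,3,2-dioxaborolan-2-yl)ethane-1,2-diol (boryl diol) | OC[C@@H](O)B1OC(C)(C)C(C)(C)O1 | intermediate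
8 | (S)-2-(2,2-dimethyl-1,3-dioxolan-4-yl)-4,4,5,5-tetramethyl-1,3,2-dioxaborolane | CC1(C)OC[C@@H](O1)B2OC(C)(C)C(C)(C)O2 | intermediate
9 | (S)-2-(2,2-dimethyl-1,3-dioxolan-4-yl)-1,3,6,2-dioxazaborocane (diethanolamine boronate) | CC1(C)OC[C@@H](O1)B2OCCNCCO2 | intermediate
10 | (S)-2-(2,2-dimethyl-1,3-dioxolan-4-yl)-5,5-dimethyl-1,3,2-dioxaborinane | CC1(C)OC[C@@H](O1)B2OCC(C)(C)CO2 | intermediate
11 | C13-lithiated benzoate derived from 4 | C=C1CC[C@H]2C(C)(C)CCC[C@]2(C)[C@H]1CC[C@]([Li])(C)OC(=O)c3c(C(C)C)cc(C(C)C)cc3C(C)C | intermediate
12 | lithium boron ate complex of 11 and 10 | [Li+].C=C1CC[C@H]2C(C)(C)CCC[C@]2(C)[C@H]1CC[C@](C)(OC(=O)c3c(C(C)C)cc(C(C)C)cc3C(C)C)[B-]4(OCC(C)(C)CO4)[C@H]5COC(C)(C)O5 | intermediate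
13 | C13 tertiary neopentyl glycol boronic ester bearing the (S)-dioxolan-4-yl group | C=C1CC[C@H]2C(C)(C)CCC[C@]2(C)[C@H]1CC[C@](C)(B3OCC(C)(C)CO3)[C@H]4COC(C)(C)O4 | intermediate
14 | (13S,14R)-14,15-O-isopropylidenelabd-8(17)-ene-13,14,15-triol | C=C1CC[C@H]2C(C)(C)CCC[C@]2(C)[C@H]1CC[C@](C)(O)[C@H]3COC(C)(C)O3 | intermediate
15 | (13S,14R)-labd-8(17)-ene-13,14,15-triol | C=C1CC[C@H]2C(C)(C)CCC[C@]2(C)[C@H]1CC[C@](C)(O)[C@H](O)CO | intermediate
16 | (13S,14R)-13,14-dihydroxylabd-8(17)-en-15-yl acetate | C=C1CC[C@H]2C(C)(C)CCC[C@]2(C)[C@H]1CC[C@](C)(O)[C@H](O)COC(C)=O | intermediate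
17 | (13S,14R)-15-acetoxy-13-hydroxylabd-8(17)-en-14-yl propanoate | C=C1CC[C@H]2C(C)(C)CCC[C@]2(C)[C@H]1CC[C@](C)(O)[C@@H](COC(C)=O)OC(=O)CC | target

## Step count and risks

Total: 9 steps. Longest linear sequence: 7 steps (steps 1, 2, 3, 6, 7, 8, 9); the boronate branch (steps 4, 5) joins at step 6.

**Step 6 (proposed new method).** The hindered tertiary organolithium may add to boron slowly or reversibly, so that the ate complex reverts on warming and C13 loses its configuration. A glycol oxygen may migrate in place of C14, or the dioxolane oxygen may be lost by β-elimination.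

Fallback, known chemistry, from 2 back to 15: the C13–C14 bond is made as a C=C bond and oxidised afterwards.
- Horner–Wadsworth–Emmons olefination of 2 (triethyl phosphonoacetate, NaH, THF) should give ethyl (13E)-labda-8(17),13-dien-15-oate F1, the E isomer being separated by chromatography.
- Reduction with i-Bu2AlH (CH2Cl2, −78 °C) should give (13E)-labda-8(17),13-dien-15-ol F2.
- Sharpless epoxidation (Ti(Oi-Pr)4, L-(+)-diethyl tartrate, t-BuOOH, 4 Å sieves, CH2Cl2, −20 °C) should give (13S,14S)-13,14-epoxylabd-8(17)-en-15-ol F3, by reagent control at the allylic alcohol only.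
- Payne rearrangement with hydroxide opening at C15 (NaOH, t-BuOH/H2O, 70 °C) inverts C14 and should give triol 15, where the route is rejoined.

**Step 5.** The acetonide may hydrolyse, or the free α-alkoxy boronic acid may protodeboronate, during acidic release from the diethanolamine adduct.

Fallback, from 5 back to 10: neopentyl glycol is brought in with the diboron reagent, so no ligand exchange is needed. Aldehyde 5 is borylated under the catalyst system of step 4 with bis(neopentyl glycolato)diboron to give (S)-2-(tert-butyldimethylsilyloxy)-1-(5,5-dimethyl-1,3,2-dioxaborinan-2-yl)ethanol F4. CSA/MeOH removes the silyl group to give (S)-1-(5,5-dimethyl-1,3,2-dioxaborinan-2-yl)ethane-1,2-diol F5, and 2,2-dimethoxypropane then closes the dioxolane to give 10.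

**Step 2.** The bulky, water-insoluble ketone may be poorly accepted by the enzyme, or facial selectivity may be incomplete, which would leave C13 epimers that cannot be separated.

Fallback, from 2 back to 3: reduction followed by kinetic resolution, which turns the epimers into separable compound classes. NaBH4 (MeOH, 0 °C) gives 3 together with (13S)-14,15-dinorlabd-8(17)-en-13-ol F6. Candida antarctica lipase B with vinyl acetate (hexane, rt) should acetylate only the 13R epimer, to (13R)-14,15-dinorlabd-8(17)-en-13-yl acetate F7, which is separated from unreacted F6 by chromatography. K2CO3/MeOH then returns 3, and F6 is recycled by oxidation to 2.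

Further compounds
F1 | step 6 | ethyl (13E)-labda-8(17),13-dien-15-oate | C=C1CC[C@H]2C(C)(C)CCC[C@]2(C)[C@H]1CC/C(C)=C/C(=O)OCC
F2 | step 6 | (13E)-labda-8(17),13-dien-15-ol | C=C1CC[C@H]2C(C)(C)CCC[C@]2(C)[C@H]1CC/C(C)=C/CO
F3 | step 6 | (13S,14S)-13,14-epoxylabd-8(17)-en-15-ol | C=C1CC[C@H]2C(C)(C)CCC[C@]2(C)[C@H]1CC[C@]3(C)O[C@H]3CO
F4 | step 5 | (S)-2-(tert-butyldimethylsilyloxy)-1-(5,5-dimethyl-1,3,2-dioxaborinan-2-yl)ethanol | CC(C)(C)[Si](C)(C)OC[C@@H](O)B1OCC(C)(C)CO1
F5 | step 5 | (S)-1-(5,5-dimethyl-1,3,2-dioxaborinan-2-yl)ethane-1,2-diol | OC[C@@H](O)B1OCC(C)(C)CO1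
F6 | step 2 | (13S)-14,15-dinorlabd-8(17)-en-13-ol | C=C1CC[C@H]2C(C)(C)CCC[C@]2(C)[C@H]1CC[C@H](C)O
F7 | step 2 | (13R)-14,15-dinorlabd-8(17)-en-13-yl acetate | C=C1CC[C@H]2C(C)(C)CCC[C@]2(C)[C@H]1CC[C@@H](C)OC(C)=O
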